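**What is asked.** If ring forms from starting material by itself and starting material then eats it, as in a consecutive-competitive pair, both rates carry c(starting material), so the split between them depends on c(ring) and one constant.

| flask | solid substrate | remark | time |
|---|---|---|---|
| blue | 0.25 M | run made earlier |  |
| green | 0.55 M | run made earlier |  |
| flask | 0.37 M |  | 30 h |

| run | time / h | solid substrate / % | ring / % | side product / % |
|---|---|---|---|---|
| blue | 1.00 | 70 | 17 | 1 |
| blue | 3.00 | 15 | 41 | 32 |
| blue | 5.00 | 0 | 47 | 51 |
| blue | 8.00 | 2 | 46 | 49 |
| blue | 10.0 | 3 | 49 | 46 |
| blue | 15.0 | 1 | 51 | 47 |
| blue | 20.0 | 0 | 52 | 49 |
| green | 1.33 | 82 | 10 | 0 |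
| green | 2.00 | 76 | 14 | 6 |
| green | 3.00 | 64 | 18 | 15 |
| green | 5.00 | 36 | 23 | 34 |
| green | 8.00 | 0 | 28 | 64 |
| green | 12.0 | 1 | 33 | 67 |
| green | 20.0 | 1 | 34 | 66 |

(scatter of a reading: 2 percentage points)

1. the state of affairs at 30 h: stopped, and by what, or still going (for what has run out or reacted, a solid counts together with what of it has only dissolved) (forward and back rates have come level / all of the solid substrate has reacted / it is still moving)
2. part of the solid substrate that has turned into other species by 30 h (what has only dissolved does not count)
3. amount of ring at 30 h, in percent of the solid substrate charged
4. amount of side product at 30 h, in percent of the solid substrate charged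

- percentages count the solid substrate that a species holds: one open dimer or side product counts as two
- percentages count the solid substrate that a species holds: one open trimer counts as three
- solid, in amounts per volume of the solution: solid substrate
- candidate steps: starting material + ring -> side product; starting material -> ring; starting material + open dimer -> open trimer; solid substrate <-> starting material; 2 starting material -> open dimer
- at the start none of the solid substrate is in solution
- what has only dissolved of solid substrate counts as not reacted
- the reaction counts as stopped when no species that holds the solid substrate changes by six tenths of a point or more over the second half of the time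

**First hours.** Solid feeds the solution at a steady pace: in green it goes at 0.0733 M h⁻¹ between 2.00 h and 5.00 h. Ring comes first, as blue shows at 1.00 h, with ring at 17% and side product at 1%.

**The middle.** As c(ring) grows, more of what dissolves goes into side product. Green ends with ring and side product at 100%, so I count the charge as these two.

**The end.** At that pace I expect the flask's solid to be gone after about 5.05 h, far sooner than 30 h, and green's readings from 12.0 h to 20.0 h move within their scatter. The end split is therefore what counts.

**My reckoning.** Let m be the ring made so far, eaten or not. Each eaten ring took one more starting material, so m = (charge + c(ring))/2, and c(ring) = a(1 − e^(−m/a)). Green ends at 0.187 M of ring, with 0.737 M for charge plus ring. Going round from a = c(ring) gives 0.217 M, then 0.229 M, then 0.234 M, and last, as a reading from green with its scatter, the ring ceiling a = 0.236 M, the c(ring) at which ring is eaten as fast as it forms.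

For the flask, start with no ring in m: c(ring) is 0.128 M. Put that back and get 0.154 M, then 0.158 M. That is ring 42.7% and side product 57.3%.

**The forecast.** It says all of the solid substrate has reacted, conversion 100%, ring 43%, side product 57%: “so the reaction is over by 30 h”.

**The result.** The flask gives all of the solid substrate has reacted, conversion 100%, ring 40.1%, side product 57.2%, so the forecast stands.

    starting material + ring → side product (k = 0.00470 M⁻¹ s⁻¹)
    starting material → ring (k = 0.00100 s⁻¹)
    starting material + open dimer → open trimer (k = 0.00120 M⁻¹ s⁻¹)
    solid substrate ⇌ starting material, rate k4*(cs4 - [starting material]) while solid is left; crystals form when [starting material] > cs4 (solubility = 41.0 mM, k = 6.90 × 10⁻⁴ s⁻¹)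
    2 starting material → open dimer (k = 0.00140 M⁻¹ s⁻¹)

**Ceiling again.** The flask's c(ring) is 0.148 M, below 0.236 M, and 2.6 percentage points under my share. For the neighbour charged with 1.5 M, two rounds give 0.226 M, then 0.230 M, which is ring 15.3%. That neighbour holds ring 13.9% and side product 83.9%.

Readings and results come from a simulation from invented constants; scatter was added.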